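We decide to reckon the flask from its first minutes, not from its last days.

| setting | south-west | west | north | flask |
|---|---|---|---|---|
| starting material | 0.025 M | 0.038 M | 0.050 M | 0.050 M |
| coupling partner | 0.0525 M | 0.0525 M | 0.0525 M | 0.0525 M |
| other conformer | 0.025 M | 0.025 M | 0.013 M | 0.0250 M |
| remark | run made earlier | run made earlier | run made earlier |  |
| time |  |  |  | 8.0 d |

| run | time / d | target / % | isomer of the product / % | starting material / % |
|---|---|---|---|---|
| south-west | 0.417 | 29.7 | 38.6 | 13.5 |
| south-west | 0.625 | 32.4 | 43.8 | 10.6 |
| south-west | 0.833 | 35.5 | 46.6 | 8.1 |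
| south-west | 1.25 | 37.2 | 49.2 | 5.4 |
| south-west | 2.08 | 40.0 | 52.8 | 3.3 |
| south-west | 3.00 | 40.5 | 54.5 | 1.6 |
| south-west | 5.00 | 42.5 | 56.4 | 1.5 |
| west | 0.417 | 27.6 | 35.6 | 16.8 |
| west | 0.625 | 30.6 | 39.9 | 13.7 |
| west | 0.833 | 32.4 | 41.0 | 12.1 |
| west | 1.25 | 33.3 | 44.2 | 9.5 |
| west | 2.08 | 34.5 | 46.1 | 8.5 |
| west | 3.00 | 36.5 | 46.9 | 8.3 |
| west | 5.00 | 35.5 | 47.2 | 8.0 |
| north | 1.04 | 33.1 | 42.8 | 11.0 |
| north | 2.08 | 35.9 | 46.1 | 8.9 |
| north | 3.00 | 35.3 | 46.7 | 8.3 |
| north | 4.00 | 35.7 | 47.4 | 8.6 |
| north | 5.00 | 36.1 | 47.0 | 7.6 |

(each reading ± 0.5 percentage points)



- share of target in target plus isomer of the product at 3.0 min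
- share of target in target plus isomer of the product at 3.0 h
- share of target in target plus isomer of the product at 8.0 d

The readings look contradictory: the north run was charged at 79.4% starting material and the south-west run at 50.0%, yet target takes 43.6% and 43.0% of the product. These fit if a share read after hours reflects the late conformer mixture rather than the charge.

So we carry a selectivity factor: target formed over isomer of the product, divided by the ratio of starting material to other conformer feeding them, taking both couplings as first order in each conformer. The latest west and north readings together give target to isomer 0.760 and, by difference, other conformer to starting material 1.19, so the factor, a reading that treats this late ratio as standing through those runs, is 0.906.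

The flask opens at a conformer ratio of 2.00, giving a momentary share of 64.4%, and ends near ratio 0.839, giving 43.2%. The earliest reading, at 0.417 d, comes later than 3.0 min, so we replace the curve between by the mean of its ends, 1.42, and commit to 56.3% at 3.0 min; this is an estimate, and we hold it within the range of those two end shares.

The forecast gives 44%, 43.3% and 43.2%, holding that “a relaxation time of up to about 10 min is not excluded”. We stand 12 percentage points above it at 3.0 min.

The flask gives 58.7%, 43.9% and 43.4%.

    coupling partner + other conformer → isomer of the product (k = 4.10 L mol⁻¹ h⁻¹)
    starting material + coupling partner → target (k = 3.70 L mol⁻¹ h⁻¹)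
    starting material ⇌ other conformer (K = 1.20, k = 6.90 h⁻¹)

In the flask, starting material and other conformer relaxed with a half-life of 0.0548 h by that step alone, both ways together, while the couplings did half their turnover up to 8.0 d by 0.122 d for target and 0.126 d for isomer of the product, and coupling partner, the limiting reagent, stood at 0.00633% of its charge at 4.00 d. Through the factor, the flask's share at 3.0 min means a mean conformer ratio of 1.57. The neighbour flask with 0.020 M starting material opens at ratio 0.800, the mean of that and the late ratio gives through the factor 42.6%, and its simulated share at 3.0 min is 42.2%.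

(Readings and results are simulated for an exercise.)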